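The intermediate is the species asked about, and ochre has a close neighbour in the north-east run: both have the same equivalents and loading, with substrate charges of 0.060 M and 0.039 M.

all flasks: catalyst 0.36 mol%
- north-east: substrate 0.039 M; coupling partner 1 equiv; run made earlier
- south-west: substrate 1.4 M; coupling partner 1 equiv; run made earlier
- ochre: substrate 0.060 M; coupling partner 1.00 equiv; time 3.0 min
- blue: substrate 0.20 M; coupling partner 1.00 equiv; time 3.0 min
- grey: substrate 0.60 M; coupling partner 1.00 equiv; time 3.0 min
- amber: substrate 2.0 M; coupling partner 1.00 equiv; time 3.0 min

| run | time / s | intermediate / % | target / % | substrate / % |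
|---|---|---|---|---|
| north-east | 10.0 | 34 | 0 | 63 |
| north-east | 15.0 | 50 | 0 | 50 |
| north-east | 25.0 | 67 | 2 | 31 |
| north-east | 40.0 | 86 | 0 | 17 |
| north-east | 50.0 | 87 | 0 | 11 |
| north-east | 80.0 | 95 | 2 | 2 |
| north-east | 90.0 | 99 | 2 | 3 |
| south-west | 10.0 | 25 | 73 | 0 |
| south-west | 12.0 | 20 | 80 | 0 |
| south-west | 15.0 | 20 | 82 | 1 |
| south-west | 25.0 | 10 | 90 | 0 |
| south-west | 40.0 | 10 | 95 | 0 |
| south-west | 60.0 | 8 | 94 | 1 |
| south-west | 90.0 | 2 | 95 | 1 |

(scatter of a reading: 1.5 percentage points)

- the earlier runs were read with a standard deviation of 1.5 percentage points
- "hardly changes" means that all values lie within two and a half points (for a concentration: within two and a half percent of the largest)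

1. [intermediate] at the end for ochre, blue, grey, amber, in this order
2. how that number moves from the first to the last of them (hardly changes / falls all the way / falls, then rises / rises, then falls / rises all the way)

In north-east the substrate reads 50% at 15.0 s, so its half-time is short against the time asked. At 90.0 s the intermediate reads 99% and the target 2%. In ochre, therefore, the coupling of the intermediate is taken as the rate-limiting step.

The reckoning here assumes that this step needs intermediate, coupling partner and catalyst. At one equivalent the first two stay equal, each a fraction f of the charge, and the fixed loading ties the catalyst to the charge. So the reciprocal of f grows linearly with time, with a slope that goes as the square of the charge.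

South-west's intermediate reading of 25% at 10.0 s puts at 0.191 M the half-way charge, the substrate charge with half of itself left as intermediate after 3.0 min. This is a reading and carries the scatter. North-east's substrate reads 3% at 90.0 s, and the smallest charge of the row, 0.060 M, stands above north-east's. For the charges of the row at this loading, with the first step taken as over by 3.0 min, f is one over one plus the squared ratio of charge to half-way charge. Across these charges the concentration of intermediate therefore peaks at the half-way charge, and a charge below it mirrors one above it.

North-east at 90.0 s reckons to 2.04% target. Ochre gets 4.73 times north-east's count, which still leaves f at 91.0%.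

The row reckoned here is 0.0546 M, 0.0951 M, 0.0550 M and 0.0180 M. The forecast gives 0.055 M, 0.1 M, 0.059 M and 0.019 M, and its shape is "rises, then falls". It reads the south-west tail as “second order in the fraction remaining”. Its blue value stands higher than the one here.

The flask gives 0.0547 M, 0.0935 M, 0.0526 M and 0.0168 M, so the row rises, then falls, and the forecast stands on both counts.

    substrate + catalyst → catalyst + intermediate (k = 320 L mol⁻¹ s⁻¹)
    coupling partner + catalyst + intermediate → catalyst + target (k = 45.0 L² mol⁻² s⁻¹)
    substrate + target → side product (k = 0.00260 L mol⁻¹ s⁻¹)

The row turns at 0.19 M of substrate. Time enters beside the squared ratio, so the half-way charge serves at later times too. Ochre at ten times the time asked reckons to f of 50.2% and holds 49.0%. Blue at 30.0 min reckons to 8.32% and holds 7.91%.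

(The earlier runs and the new flask stem from a simulated flask for an exercise, noise included.)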